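**Slow ring.** Slow means nothing until you say against what, so here you hold the making of ring against the pairing of substrate, and their ratio is what a charge buys.

| flask | substrate | remark | time |
|---|---|---|---|
| larch | 1.1 M | run made earlier |  |
| grey | 2.3 M |  | 4.0 h |
| teal | 2.3 M |  | 10 h |
| violet | 2.3 M |  | 25 h |

larch run (percent of the substrate charged)

| time / h | open dimer / % | substrate / % | ring / % | open trimer / % |
|---|---|---|---|---|
| 0.833 | 57 | 40 | 10 | 2 |
| 1.50 | 67 | 23 | 7 | 4 |
| 2.50 | 75 | 15 | 10 | 0 |
| 3.00 | 75 | 14 | 11 | 0 |
| 4.00 | 74 | 11 | 13 | 2 |
| 5.00 | 75 | 11 | 16 | 2 |

(scatter of a reading: 2 percentage points)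

- a species is counted by the substrate in it: one open dimer counts as two
- a species is counted by the substrate in it: one open trimer counts as three

* which of these there is most of at the end, counted by the substrate in it, grey (ring / open dimer / substrate / open trimer)
* which of these there is most of at the end, counted by the substrate in it, teal (ring / open dimer / substrate / open trimer)
* which of these there is most of at the end, counted by the substrate in it, violet (ring / open dimer / substrate / open trimer)
* how much there is at the end of the one of these that leads, in percent of the substrate charged: grey
* how much there is at the end of the one of these that leads, in percent of the substrate charged: teal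
* how much there is at the end of the one of these that leads, in percent of the substrate charged: violet

**Ring constant.** In larch, ring gains 6 percentage points between 2.50 h and 5.00 h while substrate averages 13.0%, and dividing gives a first-order constant of 0.185 h⁻¹. The first reading, divided the same way with substrate averaged from the charge, gives 0.171 h⁻¹, close to it. So I take ring to follow [substrate] to the first power.

**Pairing constant.** When two substrate molecules must meet, the rate goes with [substrate] squared, and 1/[substrate] climbs in a straight line with time. Larch stands at 15% at 2.50 h, so that climb is 5.72 × 10⁻⁴ M⁻¹ s⁻¹, a reading with its scatter.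

**The factor.** Rate into open dimer over rate into ring is b[substrate]/k, with b the pairing constant and k the ring constant. At the grey charge of 2.3 M this gives F = 25.7, the selectivity factor at the start. When a fraction a of the charge is left, the ratio has fallen to Fa. Each bit of substrate then goes to ring with share 1/(1+Fa), and summing those shares gives a logarithm: ring = ln((1+F)/(1+Fa))/F.

**My reckoning.** Neglecting ring, a = 1/(1+b[substrate]t) with the charged [substrate]: 5.01% in grey, 2.07% in teal, 0.837% in violet. Ring comes to 9.57%, 11.1% and 12.0%. Allowing 2% for open trimer, as in the last larch reading, I expect open dimer to lead at 83.4%, 84.8% and 85.1%.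

**The forecast.** It also has open dimer leading, but at 80%, 72% and 57%, lower than mine in violet, on the ground that “Ring keeps growing at about 2%/h”.

**The flasks.** Grey holds open dimer at 85.3%, teal at 86.5%, violet at 86.6%.

    substrate → ring (k = 3.60 × 10⁻⁵ s⁻¹)
    2 substrate → open dimer (k = 2.20 × 10⁻⁴ M⁻¹ s⁻¹)
    substrate + open dimer → open trimer (k = 2.10 × 10⁻⁶ M⁻¹ s⁻¹)

**Fading ratio.** In grey, the rate at which substrate is used into open dimer over that into ring is 28 at the start and 1.3 at 4.00 h, lower at the end, and my F of 25.7 with the 4.7% left in grey gives ring 9.70%, where the flask has 8.91%. A neighbour of grey charged with 1.4 M has F = 15.6, and with its 7.4% left the rule gives ring 13.1%, where that flask has 12.1%.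

The readings stem from a simulated flask for an exercise; the scatter is artificial.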